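**Retrosynthetic overview**
- The target is the hydrated hetero-Diels–Alder dimer of one α-methylene-δ-lactone cembranolide: the [4+2] step forms C17–C17′ and O–C15′, and water then opens the ketene acetal.
- The monomer comes from α-methylenation of the saturated epoxy lactone; the 11,12-epoxide comes from the (11S,12S)-diol with overall retention.
- The 14-membered ring is closed by B-alkyl Suzuki–Miyaura coupling at C6–C7; C1–C14 is made by copper-catalysed 1,4-addition to a 6-substituted dihydropyranone, which sets C1 trans to C3.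
- Both halves (C1–C6 and C7–C14) come from one acetonide alcohol, made by chelation-controlled vinyl addition to the methyl ketone of (S)-α-hydroxy-γ-butyrolactone (this sets C3/C4 and C11/C12).
- Ring order: δ-lactone, then 14-membered carbocycle, then epoxide, then dihydropyran (formed in the cycloaddition, opened by water).

Assumption: (S)-α-hydroxy-γ-butyrolactone (from L-malic acid) is bought as the only chiral material; cembrane numbering is used (C1 = ring CH carrying C15; C16 = lactone C=O bound through O to C3; C17 = exocyclic CH2; methyls on C4, C8, C12).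

**Step 1**
Reactants: 1 (S)-α-hydroxy-γ-butyrolactone
Product: 2 (S)-3,5-dihydroxypentan-2-one (open form of its cyclic hemiketal)
Conditions: MeLi (2.2 equiv), THF, −78 °C; AcOH quench at −78 °C
Reagents that add atoms: methyllithium [Li]C
Why: After deprotonation of the OH, nucleophilic acyl addition of MeLi stops at the lithium hemiketal at −78 °C, so quenching gives the methyl ketone with the stereocentre untouched.

**Step 2**
Reactants: 2 (S)-3,5-dihydroxypentan-2-one
Product: 3 (3S,4S)-4-methylhex-5-ene-1,3,4-triol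
Conditions: CH2=CHMgBr (3.5 equiv), THF, −78 to 0 °C
Reagents that add atoms: vinylmagnesium bromide C=C[Mg]Br
Why: Cram-chelate-controlled Grignard addition: magnesium bridges the α-alkoxide and the ketone, and vinyl adds on the face opposite the CH2CH2O chain, setting the tertiary carbinol as 4S.

**Step 3**
Reactants: 3 (3S,4S)-4-methylhex-5-ene-1,3,4-triol
Product: 4 2-[(4S,5S)-2,2,5-trimethyl-5-vinyl-1,3-dioxolan-4-yl]ethanol
Conditions: Me2C(OMe)2, PPTS (cat.), acetone, rt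
Reagents that add atoms: 2,2-dimethoxypropane COC(C)(C)OC
Why: Thermodynamic acetonide formation favours the five-membered dioxolane of the 1,2-diol over the 1,3-dioxane, leaving the primary alcohol free.

**Step 4**
Reactants: 4 2-[(4S,5S)-2,2,5-trimethyl-5-vinyl-1,3-dioxolan-4-yl]ethanol
Product: 5 2-[(4S,5S)-2,2,5-trimethyl-5-vinyl-1,3-dioxolan-4-yl]acetaldehyde
Conditions: TEMPO (cat.), PhI(OAc)2, CH2Cl2, rt
Reagents that add atoms: none
Why: Oxoammonium (TEMPO) oxidation takes the primary alcohol to the aldehyde under conditions that leave the acetonide and vinyl group alone.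

**Step 5**
Reactants: 5 2-[(4S,5S)-2,2,5-trimethyl-5-vinyl-1,3-dioxolan-4-yl]acetaldehyde
Product: 6 methyl (2Z)-4-[(4S,5S)-2,2,5-trimethyl-5-vinyl-1,3-dioxolan-4-yl]but-2-enoate
Conditions: (CF3CH2O)2P(O)CH2CO2Me, KN(SiMe3)2, 18-crown-6, THF, −78 °C
Reagents that add atoms: methyl bis(2,2,2-trifluoroethyl)phosphonoacetate COC(=O)CP(=O)(OCC(F)(F)F)OCC(F)(F)F
Why: The Still–Gennari variant of the Horner–Wadsworth–Emmons olefination gives the Z-enoate needed for lactonisation.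

**Step 6**
Reactants: 6 methyl (2Z)-4-[(4S,5S)-2,2,5-trimethyl-5-vinyl-1,3-dioxolan-4-yl]but-2-enoate
Product: 8 (6S)-6-[(2S)-2-hydroxybut-3-en-2-yl]-5,6-dihydro-2H-pyran-2-one, via diol ester 7 (not isolated)
Conditions: AcOH/H2O (4:1), 50 °C
Reagents that add atoms: none
Why: Acid hydrolysis of the acetonide frees the secondary OH, which lactonises onto the Z-enoate (six-membered ring), while the tertiary OH would need a seven-membered ring and stays free.

**Step 7**
Reactants: 8 (6S)-6-[(2S)-2-hydroxybut-3-en-2-yl]-5,6-dihydro-2H-pyran-2-one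
Product: 9 (6S)-6-[(2S)-2-(triethylsilyloxy)but-3-en-2-yl]-5,6-dihydro-2H-pyran-2-one
Conditions: Et3SiOTf, 2,6-lutidine, CH2Cl2, −78 to 0 °C
Reagents that add atoms: triethylsilyl triflate CC[Si](CC)(CC)OS(=O)(=O)C(F)(F)F
Why: Silylation of the tertiary alcohol with the silyl triflate prevents quenching of the Grignard reagent and oxa-Michael closure onto the enoate in step 12.

**Step 8**
Reactants: 4 2-[(4S,5S)-2,2,5-trimethyl-5-vinyl-1,3-dioxolan-4-yl]ethanol
Product: 10 (4S,5S)-4-(2-iodoethyl)-2,2,5-trimethyl-5-vinyl-1,3-dioxolane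
Conditions: I2, PPh3, imidazole, CH2Cl2, 0 °C
Reagents that add atoms: iodine II
Why: Appel-type (Garegg–Samuelsson) iodination converts the primary alcohol to the iodide by SN2 displacement of the oxyphosphonium.

**Step 9**
Reactants: 10 (4S,5S)-4-(2-iodoethyl)-2,2,5-trimethyl-5-vinyl-1,3-dioxolane
Product: 11 (4S,5S)-4-(but-3-ynyl)-2,2,5-trimethyl-5-vinyl-1,3-dioxolane
Conditions: LiC≡CH·H2NCH2CH2NH2, DMSO, rt
Reagents that add atoms: lithium acetylide (ethylenediamine complex) [Li]C#C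
Why: SN2 alkylation of the acetylide on the unhindered primary iodide installs C7 and C8.

**Step 10**
Reactants: 11 (4S,5S)-4-(but-3-ynyl)-2,2,5-trimethyl-5-vinyl-1,3-dioxolane
Product: 13 (4S,5S)-4-[(E)-4-bromo-3-methylbut-3-enyl]-2,2,5-trimethyl-5-vinyl-1,3-dioxolane, via alkenylalane 12 (not isolated)
Conditions: AlMe3 (2 equiv), Cp2ZrCl2 (0.25 equiv), CH2Cl2, 0 °C to rt; then NBS, THF, −20 °C
Reagents that add atoms: trimethylaluminium C[Al](C)C; N-bromosuccinimide O=C1CCC(=O)N1Br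
Why: Negishi zirconium-catalysed carboalumination adds Me and Al syn across the terminal alkyne (Me to the internal carbon), and bromodealumination with retention gives the E-trisubstituted vinyl bromide while the hindered vinyl group is untouched.

**Step 11**
Reactants: 13 (4S,5S)-4-[(E)-4-bromo-3-methylbut-3-enyl]-2,2,5-trimethyl-5-vinyl-1,3-dioxolane
Product: 15 (4S,5S)-4-[(E)-4-bromo-3-methylbut-3-enyl]-5-(2-iodoethyl)-2,2,5-trimethyl-1,3-dioxolane, via alkylzirconocene 14 (not isolated)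
Conditions: Cp2Zr(H)Cl, THF, rt; then I2, 0 °C
Reagents that add atoms: iodine II
Why: Hydrozirconation places zirconium on the terminal carbon of the only monosubstituted alkene, and iododezirconation gives the primary iodide (C14).

**Step 12**
Reactants: 15 (4S,5S)-4-[(E)-4-bromo-3-methylbut-3-enyl]-5-(2-iodoethyl)-2,2,5-trimethyl-1,3-dioxolane; 9 (6S)-6-[(2S)-2-(triethylsilyloxy)but-3-en-2-yl]-5,6-dihydro-2H-pyran-2-one
Product: 18 (4R,6S)-4-{2-[(4S,5S)-5-[(E)-4-bromo-3-methylbut-3-enyl]-2,2,4-trimethyl-1,3-dioxolan-4-yl]ethyl}-6-[(2S)-2-(triethylsilyloxy)but-3-en-2-yl]tetrahydro-2H-pyran-2-one, via Grignard reagent 16 (not isolated), via silyl ketene acetal 17 (not isolated)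
Conditions: Mg, Et2O, rt (alkyl iodide inserts, vinyl bromide does not); then CuBr·SMe2 (15 mol %), Me3SiCl, THF, −78 °C, add 9; H2O work-up
Reagents that add atoms: none
Why: Copper-catalysed, Me3SiCl-accelerated conjugate addition to the dihydropyranone occurs by axial attack anti to the pseudo-equatorial C3 substituent, giving the 4,6-trans lactone and so setting C1 as R.

**Step 13**
Reactants: 18 (conjugate adduct, name as in step 12)
Product: 20 (1R,3S,4S,7E,11S,12S)-11,12-(isopropylidenedioxy)-4-(triethylsilyloxy)cembr-7-en-16,3-olide, via alkylborane 19 (not isolated)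
Conditions: 9-BBN-H, THF, rt to 40 °C; then slow addition to Pd(dppf)Cl2 (10 mol %), AsPh3, Cs2CO3, DMF/THF/H2O, 50 °C, 1 mM
Reagents that add atoms: none
Why: 9-BBN hydroborates only the monosubstituted vinyl group, and the intramolecular B-alkyl Suzuki–Miyaura coupling with the vinyl bromide closes the 14-membered ring at C6–C7 with retention of the E geometry.

**Step 14**
Reactants: 20 (protected macrocycle, name as in step 13)
Product: 21 (1R,3S,4S,7E,11S,12S)-4,11,12-trihydroxycembr-7-en-16,3-olide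
Conditions: AcOH/THF/H2O (3:1:1), 55 °C
Reagents that add atoms: none
Why: Mild acid hydrolysis removes the acetonide and the silyl ether without ionising the tertiary alcohols or protonating the trisubstituted alkene.

**Step 15**
Reactants: 21 (1R,3S,4S,7E,11S,12S)-4,11,12-trihydroxycembr-7-en-16,3-olide
Product: 24 (1R,3S,4S,7E,11S,12S)-11,12-epoxy-4-hydroxycembr-7-en-16,3-olide, via cyclic orthoacetate 22 (not isolated), via bromo acetate 23 (not isolated)
Conditions: MeC(OMe)3, PPTS (cat.), CH2Cl2, rt; AcBr, CH2Cl2, 0 °C; K2CO3, MeOH, 0 °C; PPTS work-up (recloses any opened lactone)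
Reagents that add atoms: none
Why: Kolb–Sharpless diol-to-epoxide conversion: bromide opens the acetoxonium ion at secondary C11 with inversion, and the C12 alkoxide freed by acetate cleavage displaces bromide with a second inversion, so the (11S,12S)-diol gives the trans (11S,12S)-epoxide with net retention.

**Step 16**
Reactants: 24 (1R,3S,4S,7E,11S,12S)-11,12-epoxy-4-hydroxycembr-7-en-16,3-olide
Product: 27 (1R,3S,4S,7E,11S,12S)-11,12-epoxy-4-hydroxycembra-7,15(17)-dien-16,3-olide, via Mannich base 25 (not isolated), via ammonium iodide 26 (not isolated)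
Conditions: LiN(i-Pr)2 (2.2 equiv), THF, −78 °C; CH2=NMe2+ I−, −78 °C to rt; MeI, CH2Cl2/MeOH, rt; aq NaHCO3
Reagents that add atoms: N,N-dimethylmethyleneiminium iodide C=[N+](C)C.[I-]
Why: Eschenmoser α-methylenation: the lactone enolate undergoes a Mannich reaction at its only α-CH2, and quaternisation followed by β-elimination gives the exocyclic methylene without touching C1.

**Step 17**
Reactants: 27 (two molecules)
Product: 29 target dimer CNP0186476.4, via spiro ketene acetal 28 (not isolated)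
Conditions: neat, BHT (1 mol %), 90 °C, sealed tube; then THF/pH 5 acetate buffer, rt; then DBU (0.1 equiv), CH2Cl2, rt
Reagents that add atoms: water O
Why: Thermal hetero-Diels–Alder dimerisation (one lactone as the O=C16–C15=C17 oxadiene, the other C15′=C17′ as dienophile) forms C17–C17′ and O–C15′ on the face anti to the C14′ arm, and hydrolysis of the ketene acetal expels the α-acyl tertiary alkoxide to leave the C15′ OH, while C15 settles as the 1,15-trans epimer by protonation and base equilibration of this epimerisable centre.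

**Compound list**
1 | (S)-α-hydroxy-γ-butyrolactone | O[C@H]1CCOC1=O | starting material
2 | (S)-3,5-dihydroxypentan-2-one | CC(=O)[C@@H](O)CCO | intermediate
3 | (3S,4S)-4-methylhex-5-ene-1,3,4-triol | OCC[C@H](O)[C@@](C)(O)C=C | intermediate
4 | 2-[(4S,5S)-2,2,5-trimethyl-5-vinyl-1,3-dioxolan-4-yl]ethanol | OCC[C@@H]1OC(C)(C)O[C@@]1(C)C=C | intermediate
5 | 2-[(4S,5S)-2,2,5-trimethyl-5-vinyl-1,3-dioxolan-4-yl]acetaldehyde | O=CC[C@@H]1OC(C)(C)O[C@@]1(C)C=C | intermediate
6 | methyl (2Z)-4-[(4S,5S)-2,2,5-trimethyl-5-vinyl-1,3-dioxolan-4-yl]but-2-enoate | COC(=O)/C=C\C[C@@H]1OC(C)(C)O[C@@]1(C)C=C | intermediate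
7 | methyl (2Z,5S,6S)-5,6-dihydroxy-6-methylocta-2,7-dienoate | COC(=O)/C=C\C[C@H](O)[C@@](C)(O)C=C | intermediate
8 | (6S)-6-[(2S)-2-hydroxybut-3-en-2-yl]-5,6-dihydro-2H-pyran-2-one | O=C1C=CC[C@H](O1)[C@@](C)(O)C=C | intermediate
9 | (6S)-6-[(2S)-2-(triethylsilyloxy)but-3-en-2-yl]-5,6-dihydro-2H-pyran-2-one | O=C1C=CC[C@H](O1)[C@@](C)(O[Si](CC)(CC)CC)C=C | intermediate
10 | (4S,5S)-4-(2-iodoethyl)-2,2,5-trimethyl-5-vinyl-1,3-dioxolane | ICC[C@@H]1OC(C)(C)O[C@@]1(C)C=C | intermediate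
11 | (4S,5S)-4-(but-3-ynyl)-2,2,5-trimethyl-5-vinyl-1,3-dioxolane | C#CCC[C@@H]1OC(C)(C)O[C@@]1(C)C=C | intermediate
12 | dimethyl{(1E)-2-methyl-4-[(4S,5S)-2,2,5-trimethyl-5-vinyl-1,3-dioxolan-4-yl]but-1-enyl}alane | C[Al](C)/C=C(\C)CC[C@@H]1OC(C)(C)O[C@@]1(C)C=C | intermediate
13 | (4S,5S)-4-[(E)-4-bromo-3-methylbut-3-enyl]-2,2,5-trimethyl-5-vinyl-1,3-dioxolane | Br/C=C(\C)CC[C@@H]1OC(C)(C)O[C@@]1(C)C=C | intermediate
14 | chlorobis(cyclopentadienyl){2-[(4S,5S)-5-[(E)-4-bromo-3-methylbut-3-enyl]-2,2,4-trimethyl-1,3-dioxolan-4-yl]ethyl}zirconium | Br/C=C(\C)CC[C@@H]1OC(C)(C)O[C@@]1(C)CC[Zr](Cl)(C2C=CC=C2)C2C=CC=C2 | intermediate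
15 | (4S,5S)-4-[(E)-4-bromo-3-methylbut-3-enyl]-5-(2-iodoethyl)-2,2,5-trimethyl-1,3-dioxolane | Br/C=C(\C)CC[C@@H]1OC(C)(C)O[C@@]1(C)CCI | intermediate
16 | {2-[(4S,5S)-5-[(E)-4-bromo-3-methylbut-3-enyl]-2,2,4-trimethyl-1,3-dioxolan-4-yl]ethyl}magnesium iodide | Br/C=C(\C)CC[C@@H]1OC(C)(C)O[C@@]1(C)CC[Mg]I | intermediate
17 | O-trimethylsilyl ketene acetal of lactone 18 | C[Si](C)(C)OC1=C[C@H](CC[C@]2(C)OC(C)(C)O[C@H]2CC/C(C)=C/Br)C[C@H](O1)[C@@](C)(O[Si](CC)(CC)CC)C=C | intermediate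
18 | (4R,6S)-4-{2-[(4S,5S)-5-[(E)-4-bromo-3-methylbut-3-enyl]-2,2,4-trimethyl-1,3-dioxolan-4-yl]ethyl}-6-[(2S)-2-(triethylsilyloxy)but-3-en-2-yl]tetrahydro-2H-pyran-2-one | O=C1C[C@H](CC[C@]2(C)OC(C)(C)O[C@H]2CC/C(C)=C/Br)C[C@H](O1)[C@@](C)(O[Si](CC)(CC)CC)C=C | intermediate
19 | B-alkyl-9-BBN from 18 (vinyl group converted to CH2CH2–9-borabicyclo[3.3.1]nonan-9-yl) | O=C1C[C@H](CC[C@]2(C)OC(C)(C)O[C@H]2CC/C(C)=C/Br)C[C@H](O1)[C@@](C)(O[Si](CC)(CC)CC)CCB3C4CCCC3CCC4 | intermediate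
20 | (1R,3S,4S,7E,11S,12S)-11,12-(isopropylidenedioxy)-4-(triethylsilyloxy)cembr-7-en-16,3-olide | C/C1=C\CC[C@](C)(O[Si](CC)(CC)CC)[C@@H]2C[C@@H](CC[C@]3(C)OC(C)(C)O[C@H]3CC1)CC(=O)O2 | intermediate
21 | (1R,3S,4S,7E,11S,12S)-4,11,12-trihydroxycembr-7-en-16,3-olide | C/C1=C\CC[C@](C)(O)[C@@H]2C[C@@H](CC[C@](C)(O)[C@@H](O)CC1)CC(=O)O2 | intermediate
22 | 11,12-O-(1-methoxyethylidene) derivative of 21 | C/C1=C\CC[C@](C)(O)[C@@H]2C[C@@H](CC[C@]3(C)OC(C)(OC)O[C@H]3CC1)CC(=O)O2 | intermediate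
23 | (1R,3S,4S,7E,11R,12S)-12-acetoxy-11-bromo-4-hydroxycembr-7-en-16,3-olide | C/C1=C\CC[C@](C)(O)[C@@H]2C[C@@H](CC[C@](C)(OC(C)=O)[C@H](Br)CC1)CC(=O)O2 | intermediate
24 | (1R,3S,4S,7E,11S,12S)-11,12-epoxy-4-hydroxycembr-7-en-16,3-olide | C/C1=C\CC[C@](C)(O)[C@@H]2C[C@@H](CC[C@]3(C)O[C@H]3CC1)CC(=O)O2 | intermediate
25 | 15-(dimethylaminomethyl) derivative of 24 | C/C1=C\CC[C@](C)(O)[C@@H]2C[C@@H](CC[C@]3(C)O[C@H]3CC1)C(CN(C)C)C(=O)O2 | intermediate
26 | 15-(trimethylammoniomethyl) derivative of 24, iodide | C/C1=C\CC[C@](C)(O)[C@@H]2C[C@@H](CC[C@]3(C)O[C@H]3CC1)C(C[N+](C)(C)C)C(=O)O2.[I-] | intermediate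
27 | (1R,3S,4S,7E,11S,12S)-11,12-epoxy-4-hydroxycembra-7,15(17)-dien-16,3-olide (monomer) | C/C1=C\CC[C@](C)(O)[C@@H]2C[C@@H](CC[C@]3(C)O[C@H]3CC1)C(=C)C(=O)O2 | intermediate
28 | hetero-Diels–Alder dimer (dihydropyran ketene acetal fused to lactone A, spiro to lactone B at C15′) | C/C1=C\CC[C@](C)(O)[C@@H]2C[C@@H](CC[C@]3(C)O[C@H]3CC1)C4=C(O2)O[C@]5(CC4)C(=O)O[C@H]6C[C@H]5CC[C@]7(C)O[C@H]7CC/C(C)=C/CC[C@]6(C)O | intermediate
29 | target dimer CNP0186476.4 | C/C1=C\CC[C@](C)(O)[C@@H]2C[C@@H](CC[C@]3(C)O[C@H]3CC1)[C@H](CC[C@@]1(O)C(=O)O[C@H]3C[C@H]1CC[C@]1(C)O[C@H]1CC/C(C)=C/CC[C@]3(C)O)C(=O)O2 | target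

**Step count**
Total: 17 steps. Longest linear sequence: 13 steps (steps 1–3, 8–17; the other arm, steps 1–7 then 12–17, is also 13).

**Three steps most likely to fail**

Step 13 (macrocyclic B-alkyl Suzuki–Miyaura coupling). If ring closure at C6–C7 fails, the order of bond formation is reversed, setting out from 9 and 13. Lactone 9 is hydroborated at its vinyl group (9-BBN-H) and coupled intermolecularly with vinyl bromide 13 (Pd(dppf)Cl2, AsPh3, Cs2CO3) to give the open-chain dihydropyranone (6S)-6-[(2S,5E)-6-methyl-2-(triethylsilyloxy)-8-[(4S,5S)-2,2,5-trimethyl-5-vinyl-1,3-dioxolan-4-yl]oct-5-en-2-yl]-5,6-dihydro-2H-pyran-2-one F1. Hydrozirconation–iodination (Cp2Zr(H)Cl, then I2) of its remaining vinyl group gives the primary iodide (6S)-6-[(2S,5E)-8-[(4S,5S)-5-(2-iodoethyl)-2,2,5-trimethyl-1,3-dioxolan-4-yl]-6-methyl-2-(triethylsilyloxy)oct-5-en-2-yl]-5,6-dihydro-2H-pyran-2-one F2. Slow addition of (Me3Si)3SiH and AIBN at high dilution then closes the 14-membered ring by radical 1,4-addition of the C14 radical to the dihydropyranone, trans to the C3 substituent, and the route is rejoined at 20.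

Step 15 (diol to epoxide with retention, next to a base-sensitive lactone). If the one-pot orthoester sequence gives mixtures, a stepwise double inversion is used, setting out from 21. SOCl2/Et3N at −78 °C converts the 1,2-diol into the cyclic sulfite (1R,3S,4S,7E,11S,12S)-4-hydroxy-11,12-(sulfinyldioxy)cembr-7-en-16,3-olide F3. LiBr in DMF opens it at secondary C11 with inversion, and mild aqueous acid releases the bromohydrin (1R,3S,4S,7E,11R,12S)-11-bromo-4,12-dihydroxycembr-7-en-16,3-olide F4. DBU in CH2Cl2 closes the epoxide with a second inversion, with no methanolic base near the lactone, and the route is rejoined at 24.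

Step 17 (hetero-Diels–Alder dimerisation and hydrolysis: rate, facial selectivity, C15 epimer). If the thermal dimerisation is too slow or unselective, the C17–C17′ bond is made reductively, setting out from 27. SmI2/HMPA/t-BuOH couples two molecules tail-to-tail to the hydrodimer 17,17′-bis[(1R,3S,4S,7E,11S,12S,15S)-11,12-epoxy-4-hydroxycembr-7-en-16,3-olide] F5. Mono-enolisation (KN(SiMe3)2, 3 equiv, −78 °C) and oxidation with 2-(phenylsulfonyl)-3-phenyloxaziridine hydroxylates one C15 on the face anti to the C14 arm, and the route is rejoined at 29.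

**Further compounds**
F1 | step 13 | (6S)-6-[(2S,5E)-6-methyl-2-(triethylsilyloxy)-8-[(4S,5S)-2,2,5-trimethyl-5-vinyl-1,3-dioxolan-4-yl]oct-5-en-2-yl]-5,6-dihydro-2H-pyran-2-one | O=C1C=CC[C@H](O1)[C@@](C)(O[Si](CC)(CC)CC)CC/C=C(\C)CC[C@@H]2OC(C)(C)O[C@@]2(C)C=C
F2 | step 13 | (6S)-6-[(2S,5E)-8-[(4S,5S)-5-(2-iodoethyl)-2,2,5-trimethyl-1,3-dioxolan-4-yl]-6-methyl-2-(triethylsilyloxy)oct-5-en-2-yl]-5,6-dihydro-2H-pyran-2-one | O=C1C=CC[C@H](O1)[C@@](C)(O[Si](CC)(CC)CC)CC/C=C(\C)CC[C@@H]2OC(C)(C)O[C@@]2(C)CCI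
F3 | step 15 | (1R,3S,4S,7E,11S,12S)-4-hydroxy-11,12-(sulfinyldioxy)cembr-7-en-16,3-olide | C/C1=C\CC[C@](C)(O)[C@@H]2C[C@@H](CC[C@]3(C)OS(=O)O[C@H]3CC1)CC(=O)O2
F4 | step 15 | (1R,3S,4S,7E,11R,12S)-11-bromo-4,12-dihydroxycembr-7-en-16,3-olide | C/C1=C\CC[C@](C)(O)[C@@H]2C[C@@H](CC[C@](C)(O)[C@H](Br)CC1)CC(=O)O2
F5 | step 17 | 17,17′-bis[(1R,3S,4S,7E,11S,12S,15S)-11,12-epoxy-4-hydroxycembr-7-en-16,3-olide] | C/C1=C\CC[C@](C)(O)[C@@H]2C[C@@H](CC[C@]3(C)O[C@H]3CC1)[C@H](CC[C@@H]4C(=O)O[C@H]5C[C@H]4CC[C@]6(C)O[C@H]6CC/C(C)=C/CC[C@]5(C)O)C(=O)O2
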